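**Retrosynthetic overview**

1. Target 19 ⇐ triene lactone 18 by a last-step Schenck ene reaction of singlet oxygen: the C1 hydroperoxide with the C10=C14 methylidene is the ene retron of an E-C1=C10 alkene.
2. Butenolide (C6–O–C12, C7=C11) ⇐ ring-closing metathesis of a C6 2-(acetoxymethyl)acrylate onto a C7 methylidene; the C6 stereocentre ⇐ CBS reduction of a C6 ketone.
3. Ten-membered ring ⇐ anionic oxy-Cope ring expansion that forms C8–C9 and breaks C1–C6 of a 1-vinyl-6-isopropenylcyclohex-2-enol made from (S)-carvone; the enolate is trapped at C7.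
4. Enabling feature: with C1–C6 bonded, C9=C10–C1–C6(O)–C7=C8 is a 3-oxy-1,5-diene, and the bridge C2–C3–C4=C5 (Z alkene, C3 oxygen) is the cyclohex-2-ene ring of cis-carveol; C6 carries the lactone oxygen.
5. Ring order: cyclohexene (chiral pool) → ten-membered carbocycle (step 5) → butenolide (step 10).

Key step: step 5

Remark: ring compounds are numbered as germacranes (ring C1–C10, lactone carbons C11–C13, C14 on C10, C15 on C4). In this numbering the target is (1R,3S,6R,4Z), i.e. 1β-OOH, 3β-OAc, 12,6α-olide.

**Route**

Step 1
Reactants: 1 (S)-(+)-carvone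
Product: 2 (1S,5S)-cis-carveol
Conditions: NaBH4, CeCl3·7H2O, MeOH, −78 to 0 °C
Reagents that add atoms: none
Why: Luche 1,2-reduction with axial hydride delivery should give the pseudo-equatorial alcohol 1,3-cis to the isopropenyl group, so the carvone stereocentre sets the carbinol carbon (future C3) as S.

Step 2
Reactants: 2 (1S,5S)-cis-carveol
Product: 3 cis-carveol tert-butyldimethylsilyl ether
Conditions: TBSCl, imidazole, DMF, rt
Reagents that add atoms: tert-butyldimethylsilyl chloride, CC(C)(C)[Si](C)(C)Cl
Why: Standard silylation of a secondary allylic alcohol gives an ether that tolerates the oxidant, the organometallic reagent and KH used later.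

Step 3
Reactants: 3 cis-carveol tert-butyldimethylsilyl ether
Product: 4 (4S,6S)-4-silyloxy-3-methyl-6-isopropenylcyclohex-2-enone
Conditions: CrO3, 3,5-dimethylpyrazole, CH2Cl2, −20 °C
Reagents that add atoms: chromium trioxide, O=[Cr](=O)=O
Why: Allylic oxidation with the CrO3–3,5-dimethylpyrazole complex should attack the only free ring methylene allylic to the trisubstituted alkene (the other allylic ring position carries OTBS), giving the isopiperitenone-type enone; partial epimerisation next to the ketone would be harmless because that centre is destroyed in step 5.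

Step 4
Reactants: 4 (4S,6S)-4-silyloxy-3-methyl-6-isopropenylcyclohex-2-enone
Product: 5 (1S,4S,6S)-1-vinyl-6-isopropenylcyclohex-2-enol
Conditions: CH2=CHMgBr, CeCl3 (anhydrous), THF, −78 °C
Reagents that add atoms: vinylmagnesium bromide, C=C[Mg]Br
Why: The organocerium reagent should add 1,2 without enolising the acidic α-position, and attack anti to the neighbouring isopropenyl group (and to the OTBS face) should give the trans-1,2-dialkenyl carbinol.

Step 5
Reactants: 5 (1S,4S,6S)-1-vinyl-6-isopropenylcyclohex-2-enol
Product: 8 Mannich base of the (1(10)E,4Z)-cyclodecadien-6-one, via potassium alkoxide 6 (not isolated), via potassium enolate 7 (not isolated)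
Conditions: KH, 18-crown-6, THF, 0 °C to rt; then Me2N=CH2 I (Eschenmoser's salt), −78 °C to rt
Reagents that add atoms: N,N-dimethylmethyleneiminium iodide (Eschenmoser's salt), C[N+](C)=C.[I-]
Why: KH with 18-crown-6 turns 5 into the free tertiary alkoxide 6, whose C9=C10–C1–C6(O−)–C7=C8 unit should undergo the anionic oxy-Cope ([3,3]-sigmatropic) rearrangement through a chair transition state with both alkenyl groups pseudo-equatorial on the cyclohexene; the closest known reaction type is the ring expansion of alkenyl adducts of isopiperitenone-type enones to (Z,E)-cyclodecadienones. The ten-membered carbocycle is closed by a four-atom ring expansion (C8–C9 forms as C1–C6 breaks within one six-atom array), not by end-to-end cyclisation, so no high dilution is needed. No lasting stereocentre is made: the chair array sets the E geometry of C1=C10, the Z geometry of C4=C5 is inherited from the cyclohexene, C3 is untouched, and the C7 centre created in the trapping is erased in step 6. The step needs the [3,3] shift to win over a [1,3] shift, over fragmentation and over the alternative 1,5-diene through the ring alkene (which would need a boat across the ring); the trans-dialkenyl arrangement of 5 and the irreversible formation of enolate 7 should secure this. Because 7 is generated as a single regioisomer without equilibration, Eschenmoser's salt should alkylate it only at C7 (Mannich reaction).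

Step 6
Reactants: 8 Mannich base of the (1(10)E,4Z)-cyclodecadien-6-one
Product: 10 7-methylidene cyclodecadien-6-one, via ammonium iodide 9 (not isolated)
Conditions: MeI, CH2Cl2, rt; then aq. NaHCO3, rt
Reagents that add atoms: none
Why: Quaternisation followed by mild-base E1cB (Hofmann-type) elimination of trimethylamine should give the α-methylidene ketone without acid, which the transannularly reactive diene would not tolerate.

Step 7
Reactants: 10 7-methylidene cyclodecadien-6-one
Product: 11 (3S,6R)-7-methylidene cyclodecadien-6-ol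
Conditions: (S)-Me-CBS oxazaborolidine (cat.), catecholborane, toluene, −78 °C
Reagents that add atoms: none
Why: Corey–Bakshi–Shibata 1,2-reduction; with the α-branched C7 alkenyl flank acting as the large group and the C5 alkenyl CH as the small one, the (S)-catalyst should deliver hydride to give the 6R alcohol, and catecholborane leaves the alkenes untouched.

Step 8
Reactants: 12 2-(bromomethyl)acrylic acid
Product: 13 2-(acetoxymethyl)acrylic acid
Conditions: NaOAc, AcOH, 60 °C
Reagents that add atoms: sodium acetate, CC(=O)[O-].[Na+]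
Why: Acetate displaces the activated allylic bromide (direct and allylic substitution give the same product because the two CH2 termini of the 2-carboxyallyl unit are equivalent), and acetic acid as solvent should suppress self-alkylation of the acid.

Step 9
Reactants: 11 (3S,6R)-7-methylidene cyclodecadien-6-ol; 13 2-(acetoxymethyl)acrylic acid
Product: 15 C6 2-(acetoxymethyl)acrylate ester, via acid chloride 14 (not isolated)
Conditions: 13, (COCl)2, DMF (cat.), CH2Cl2, 0 °C to rt; then 11, pyridine, CH2Cl2, −20 to 0 °C
Reagents that add atoms: none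
Why: Acylation of the secondary alcohol with the acid chloride and pyridine proceeds with retention at C6 and avoids strongly nucleophilic amine catalysts, which would attack the 2-(acetoxymethyl)acrylate in an allylic substitution.

Step 10
Reactants: 15 C6 2-(acetoxymethyl)acrylate ester
Product: 16 (3S,6R)-13-acetoxy-3-silyloxy-germacra-1(10)E,4Z,7(11)-trien-12,6-olide
Conditions: second-generation Hoveyda-Grubbs catalyst RuCl2(H2IMes)(=CH-C6H4-2-OiPr) (cat.), toluene (dilute), 80 °C, argon purge
Reagents that add atoms: none
Why: Ring-closing metathesis of the two 1,1-disubstituted alkenes held on a five-ring-forming ester tether should give the tetrasubstituted butenolide alkene C7=C11 with loss of ethylene, while the trisubstituted ring alkenes are too hindered to take part.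

Step 11
Reactants: 16 (3S,6R)-13-acetoxy-3-silyloxy-germacra-1(10)E,4Z,7(11)-trien-12,6-olide
Product: 17 (3S,6R)-13-acetoxy-3-hydroxy-germacra-1(10)E,4Z,7(11)-trien-12,6-olide
Conditions: HF·pyridine, pyridine, THF, 0 °C to rt
Reagents that add atoms: none
Why: Buffered fluoride cleaves the secondary silyl ether, and the acetate, the butenolide and the acid-sensitive 1(10),4-diene should survive.

Step 12
Reactants: 17 (3S,6R)-13-acetoxy-3-hydroxy-germacra-1(10)E,4Z,7(11)-trien-12,6-olide
Product: 18 (3S,6R)-3,13-diacetoxy-germacra-1(10)E,4Z,7(11)-trien-12,6-olide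
Conditions: Ac2O, pyridine, DMAP (cat.), CH2Cl2, 0 °C
Reagents that add atoms: acetic anhydride, CC(=O)OC(C)=O
Why: Standard acetylation of the C3 alcohol with retention; the butenolide acetate is not displaced because its allylic terminus C7 is fully substituted.

Step 13
Reactants: 18 (3S,6R)-3,13-diacetoxy-germacra-1(10)E,4Z,7(11)-trien-12,6-olide
Product: 19 target, (1R,3S,6R)-3,13-diacetoxy-1-hydroperoxy-germacra-4Z,7(11),10(14)-trien-12,6-olide
Conditions: O2, visible light, tetraphenylporphyrin (cat.), CH2Cl2, −20 °C
Reagents that add atoms: dioxygen (as singlet oxygen), O=O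
Why: Schenck ene reaction: singlet oxygen should react only with the electron-rich C1=C10 alkene (C4=C5 is deactivated by two allylic acyloxy groups, C7=C11 is conjugated), abstract hydrogen from the C14 methyl on the more crowded side of the alkene to give the C10=C14 methylidene, and bond to C1 from the exposed outer (β) face of the trans-cyclodecene unit, which sets C1 as R.

**Compound list**

1 | (S)-(+)-carvone, (5S)-2-methyl-5-(prop-1-en-2-yl)cyclohex-2-en-1-one | CC(=C)[C@H]1CC=C(C)C(=O)C1 | starting material
2 | (1S,5S)-cis-carveol, (1S,5S)-2-methyl-5-(prop-1-en-2-yl)cyclohex-2-en-1-ol | O[C@H]1C[C@@H](C(C)=C)CC=C1C | intermediate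
3 | tert-butyldimethylsilyl ether of (1S,5S)-cis-carveol | CC(C)(C)[Si](C)(C)O[C@H]1C[C@@H](C(C)=C)CC=C1C | intermediate
4 | (4S,6S)-4-[(tert-butyldimethylsilyl)oxy]-3-methyl-6-(prop-1-en-2-yl)cyclohex-2-en-1-one | CC(C)(C)[Si](C)(C)O[C@H]1C[C@@H](C(C)=C)C(=O)C=C1C | intermediate
5 | (1S,4S,6S)-4-[(tert-butyldimethylsilyl)oxy]-1-ethenyl-3-methyl-6-(prop-1-en-2-yl)cyclohex-2-en-1-ol (OH, isopropenyl and OTBS all cis) | CC(C)(C)[Si](C)(C)O[C@H]1C[C@@H](C(C)=C)[C@](O)(C=C)C=C1C | intermediate
6 | potassium alkoxide of 5 | CC(C)(C)[Si](C)(C)O[C@H]1C[C@@H](C(C)=C)[C@]([O-])(C=C)C=C1C.[K+] | intermediate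
7 | potassium enolate (C6–O, C6=C7) of (3S,1(10)E,4Z)-3-[(tert-butyldimethylsilyl)oxy]-4,10-dimethylcyclodeca-1(10),4-dien-6-one; enolate geometry not assigned | C/C1=C\C[C@H](O[Si](C)(C)C(C)(C)C)/C(C)=C\C([O-])=CCC1.[K+] | intermediate
8 | (3S,1(10)E,4Z)-3-[(tert-butyldimethylsilyl)oxy]-7-[(dimethylamino)methyl]-4,10-dimethylcyclodeca-1(10),4-dien-6-one (C7 epimers) | C/C1=C\C[C@H](O[Si](C)(C)C(C)(C)C)/C(C)=C\C(=O)C(CN(C)C)CC1 | intermediate
9 | trimethylammonium iodide of 8 | C/C1=C\C[C@H](O[Si](C)(C)C(C)(C)C)/C(C)=C\C(=O)C(C[N+](C)(C)C)CC1.[I-] | intermediate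
10 | (3S,1(10)E,4Z)-3-[(tert-butyldimethylsilyl)oxy]-4,10-dimethyl-7-methylidenecyclodeca-1(10),4-dien-6-one | C/C1=C\C[C@H](O[Si](C)(C)C(C)(C)C)/C(C)=C\C(=O)C(=C)CC1 | intermediate
11 | (3S,6R,1(10)E,4Z)-3-[(tert-butyldimethylsilyl)oxy]-4,10-dimethyl-7-methylidenecyclodeca-1(10),4-dien-6-ol | C/C1=C\C[C@H](O[Si](C)(C)C(C)(C)C)/C(C)=C\[C@@H](O)C(=C)CC1 | intermediate
12 | 2-(bromomethyl)acrylic acid | OC(=O)C(=C)CBr | starting material
13 | 2-(acetoxymethyl)acrylic acid | CC(=O)OCC(=C)C(=O)O | intermediate
14 | 2-(acetoxymethyl)acryloyl chloride | CC(=O)OCC(=C)C(Cl)=O | intermediate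
15 | 2-(acetoxymethyl)acrylate ester of 11 at the C6 oxygen | C/C1=C\C[C@H](O[Si](C)(C)C(C)(C)C)/C(C)=C\[C@@H](OC(=O)C(=C)COC(C)=O)C(=C)CC1 | intermediate
16 | (3S,6R)-13-acetoxy-3-[(tert-butyldimethylsilyl)oxy]germacra-1(10)E,4Z,7(11)-trien-12,6-olide | C/C1=C\C[C@H](O[Si](C)(C)C(C)(C)C)/C(C)=C\[C@H]2OC(=O)C(COC(C)=O)=C2CC1 | intermediate
17 | (3S,6R)-13-acetoxy-3-hydroxygermacra-1(10)E,4Z,7(11)-trien-12,6-olide | C/C1=C\C[C@H](O)/C(C)=C\[C@H]2OC(=O)C(COC(C)=O)=C2CC1 | intermediate
18 | (3S,6R)-3,13-diacetoxygermacra-1(10)E,4Z,7(11)-trien-12,6-olide | C/C1=C\C[C@H](OC(C)=O)/C(C)=C\[C@H]2OC(=O)C(COC(C)=O)=C2CC1 | intermediate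
19 | CNP0174966.1, (1R,3S,6R)-3,13-diacetoxy-1-hydroperoxygermacra-4Z,7(11),10(14)-trien-12,6-olide | C=C1CCC2=C(COC(C)=O)C(=O)O[C@@H]2/C=C(/C)[C@@H](OC(C)=O)C[C@H]1OO | target

**Step count and risks**

Total step count: 13. Longest linear sequence: 12 steps (steps 1–7 and 9–13); step 8 is a one-step side branch.

Steps most likely to fail:

1. Step 10 (ring-closing metathesis). Initiation and ring closure between two 1,1-disubstituted alkenes may be slow, so catalyst decomposition and intermolecular metathesis of the acrylate could compete. The fallback makes the C7=C11 alkene by aldol condensation instead of metathesis; it sets out from 5 and comes back at 16. The key step would be repeated, but enolate 7 would be trapped at −78 °C with ethyl 3-acetoxy-2-oxopropanoate F1 (from ethyl bromopyruvate and KOAc) to give the aldol adduct F2 as a mixture at C7 and C11. Dehydration with Burgess reagent should give the alkylidene keto ester F3 as an E/Z mixture. Reduction with the (S)-CBS catalyst and catecholborane should give the 6R hydroxy ester F4, whose Z isomer should lactonise under PPTS catalysis to 16; the E isomer would be equilibrated by light or a thiyl radical and drained into the lactone.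

2. Step 13 (Schenck ene reaction). Oxygen may be delivered to the wrong face of C1=C10, or hydrogen may be abstracted from C2 or C9 instead of C14. The fallback replaces conformational control by a directing group; it sets out from 17 and comes back at 19. Photooxygenation of the free alcohol in a non-hydrogen-bonding solvent, where the 3β-hydroxyl should steer singlet oxygen to the same face by hydrogen bonding, would give the hydroperoxy alcohol F5. Silylation of the more acidic hydroperoxide (Et3SiCl, imidazole, −40 °C) would give the triethylsilyl peroxide F6, acetylation (Ac2O, pyridine) the acetate F7, and HF·pyridine would release 19. The selective silylation of OOH over OH is the weak point of this fallback.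

3. Step 7 (CBS reduction). Both carbonyl substituents are alkenyl, so facial discrimination may be poor, or the ring conformation may override the catalyst. The fallback accepts the wrong epimer and inverts it; it sets out from 10 and comes back at 11. Reduction under whichever conditions give it cleanly (NaBH4 with CeCl3, or the enantiomeric catalyst) would give the 6S alcohol F8. Mitsunobu inversion with 4-nitrobenzoic acid (PPh3, DIAD) would give the 6R 4-nitrobenzoate F9, and methanolysis (K2CO3, MeOH) would give 11. Allylic transposition during the Mitsunobu step would have to be watched.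

**Further compounds**

F1 | step 10 | ethyl 3-acetoxy-2-oxopropanoate | CCOC(=O)C(=O)COC(C)=O
F2 | step 10 | aldol adduct of enolate 7 and F1 (C7 and C11 epimers) | C/C1=C\C[C@H](O[Si](C)(C)C(C)(C)C)/C(C)=C\C(=O)C(C(O)(COC(C)=O)C(=O)OCC)CC1
F3 | step 10 | 7-alkylidene keto ester, C7=C11(CH2OAc)CO2Et (E/Z mixture) | C/C1=C\C[C@H](O[Si](C)(C)C(C)(C)C)/C(C)=C\C(=O)C(=C(COC(C)=O)C(=O)OCC)CC1
F4 | step 10 | (6R)-hydroxy ester from reduction of F3 (E/Z mixture) | C/C1=C\C[C@H](O[Si](C)(C)C(C)(C)C)/C(C)=C\[C@@H](O)C(=C(COC(C)=O)C(=O)OCC)CC1
F5 | step 13 | (1R,3S,6R)-13-acetoxy-1-hydroperoxy-3-hydroxygermacra-4Z,7(11),10(14)-trien-12,6-olide | C=C1CCC2=C(COC(C)=O)C(=O)O[C@@H]2/C=C(/C)[C@@H](O)C[C@H]1OO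
F6 | step 13 | triethylsilyl peroxide of F5 | C=C1CCC2=C(COC(C)=O)C(=O)O[C@@H]2/C=C(/C)[C@@H](O)C[C@H]1OO[Si](CC)(CC)CC
F7 | step 13 | 3-O-acetate of F6 (triethylsilyl peroxide of 19) | C=C1CCC2=C(COC(C)=O)C(=O)O[C@@H]2/C=C(/C)[C@@H](OC(C)=O)C[C@H]1OO[Si](CC)(CC)CC
F8 | step 7 | (3S,6S)-epimer of alcohol 11 | C/C1=C\C[C@H](O[Si](C)(C)C(C)(C)C)/C(C)=C\[C@H](O)C(=C)CC1
F9 | step 7 | (3S,6R)-4-nitrobenzoate of 11 | C/C1=C\C[C@H](O[Si](C)(C)C(C)(C)C)/C(C)=C\[C@@H](OC(=O)c2ccc(cc2)[N+](=O)[O-])C(=C)CC1
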